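**Retrosynthetic overview**
- Target ⇐ ester cleavage and acetal/silyl hydrolysis, C1 ketone reduction, and C8–O acylation of a ring B diol ester on a 1-oxodecalin.
- Ring B ⇐ C7–C8 bond: a vinyl epoxide is inverted by Pd(PPh3)4/InI into a nucleophilic 2-(alkoxycarbonyl)allylindium (C7, the β-carbon of the acrylate, acts as a homoenolate-type donor) that closes onto the CH2CHO arm.
- Vinyl epoxide ⇐ C6–C7 bond: sulfur-ylide epoxidation of the hindered ring A aldehyde; the two aldehydes are unmasked one after the other from an isobutenyl and an allyl group.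
- Ring A ⇐ conjugate addition/allylation of (R)-4-(dimethoxymethyl)-2-methylcyclohexenone ⇐ catalytic asymmetric Diels–Alder (2-silyloxy-3-methylbutadiene + acrolein), acetalisation, Saegusa oxidation.
- Ring order: ring A first (Diels–Alder), ring B second (umpolung allylation).

Numbering: locants C1–C15 are those of the target skeleton (C10 = quaternary carbon bearing methyl C14; C1 = carbinol next to it; C4 bears formyl carbon C15; C5 = ring-fusion CH; C6, C7, C8 = ring B carbons bearing OH, the acrylic unit C11–C13 (C12 = carboxyl) and the ester oxygen; C9 = ring B CH2).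
Catalyst choice: the sense of induction in step 2 is not assigned in advance; whichever antipode is needed, nothing else changes.
Assumption: the target is made in the open hydroxy-aldehyde/hydroxy-acid form of the given SMILES (its 6,15-hemiacetal ring tautomer counts as the same compound) and is isolated under buffered, non-acidic conditions.

**Step 1**
Reactants: 1 3-methylbut-3-en-2-one
Product: 2 tert-butyl(dimethyl)[(3-methylbuta-1,3-dien-2-yl)oxy]silane
Conditions: TBSOTf, Et3N, Et2O, 0 °C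
Reagents that add atoms: tert-butyldimethylsilyl triflate, CC(C)(C)[Si](C)(C)OS(=O)(=O)C(F)(F)F
Why: Soft enolisation and O-silylation at the only enolisable position gives the 2-silyloxy diene; no stereocenter is formed.

**Step 2**
Reactants: 2 tert-butyl(dimethyl)[(3-methylbuta-1,3-dien-2-yl)oxy]silane; 3 acrolein
Product: 4 (1R)-4-{[tert-butyl(dimethyl)silyl]oxy}-3-methylcyclohex-3-ene-1-carbaldehyde
Conditions: 1-(2-methylphenyl)-3,3-diphenyltetrahydro-1H,3H-pyrrolo[1,2-c][1,3,2]oxazaborole (20 mol%, the antipode that furnishes (R)-4), Tf2NH (16 mol%), CH2Cl2, −78 °C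
Reagents that add atoms: none
Why: Catalytic asymmetric Diels–Alder reaction in which the 2-silyloxy group places the formyl-bearing carbon para to it and the chiral oxazaborolidinium cation binds acrolein and shields one face, setting C4 as R.

**Step 3**
Reactants: 4 (1R)-4-{[tert-butyl(dimethyl)silyl]oxy}-3-methylcyclohex-3-ene-1-carbaldehyde
Product: 5 tert-butyl{[(4R)-4-(dimethoxymethyl)-2-methylcyclohex-1-en-1-yl]oxy}dimethylsilane
Conditions: HC(OMe)3, MeOH, pyridinium p-toluenesulfonate (5 mol%), 0 °C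
Reagents that add atoms: trimethyl orthoformate, COC(OC)OC
Why: Mild acetalisation masks C15 and removes the acidic C4–H problem (the tetrasubstituted silyl enol ether survives the buffered acid), so C4 is not touched.

**Step 4**
Reactants: 5 tert-butyl{[(4R)-4-(dimethoxymethyl)-2-methylcyclohex-1-en-1-yl]oxy}dimethylsilane
Product: 6 (4R)-4-(dimethoxymethyl)-2-methylcyclohex-2-en-1-one
Conditions: Pd(OAc)2 (1.05 equiv), MeCN, rt
Reagents that add atoms: none
Why: Saegusa–Ito oxidation of the regiodefined silyl enol ether gives the endocyclic C10=C5 enone by β-hydride elimination from the ring CH2; C4 is unaffected.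

**Step 5**
Reactants: 6 (4R)-4-(dimethoxymethyl)-2-methylcyclohex-2-en-1-one; 7 (2-methylprop-1-en-1-yl)magnesium bromide; 8 allyl bromide
Product: 10 (2R,3S,4R)-4-(dimethoxymethyl)-2-methyl-3-(2-methylprop-1-en-1-yl)-2-(prop-2-en-1-yl)cyclohexan-1-one, via magnesium enolate 9 (not isolated)
Conditions: CuBr·SMe2 (10 mol%), THF, −40 °C; then 8, DMPU, −40 °C → rt
Reagents that add atoms: none
Why: Copper-catalysed conjugate addition then enolate alkylation (three-component coupling): the alkenyl group adds to C5 anti to the C4 substituent and allyl bromide attacks the enolate face anti to the new C5 group, giving the trans,trans array with the quaternary C10 (methyl cis to the C5 substituent).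

**Step 6**
Reactants: 10 (2R,3S,4R)-4-(dimethoxymethyl)-2-methyl-3-(2-methylprop-1-en-1-yl)-2-(prop-2-en-1-yl)cyclohexan-1-one
Product: 11 (1S,2R,6R)-6-(dimethoxymethyl)-2-methyl-3-oxo-2-(prop-2-en-1-yl)cyclohexane-1-carbaldehyde
Conditions: O3 (1.0 equiv), CH2Cl2–MeOH, −78 °C; then Me2S
Reagents that add atoms: ozone, [O-][O+]=O
Why: Chemoselective ozonolysis: electrophilic ozone cleaves the electron-rich trisubstituted alkene much faster than the monosubstituted allyl group, releasing the C6 aldehyde only; no stereocenter changes.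

**Step 7**
Reactants: 12 2-(bromomethyl)prop-2-enoic acid; 13 2-(trimethylsilyl)ethanol
Product: 15 2-(trimethylsilyl)ethyl 2-(bromomethyl)prop-2-enoate, via acid chloride 14 (not isolated)
Conditions: (COCl)2, DMF (cat.), CH2Cl2, 0 °C → rt; then 13, 2,6-lutidine, 0 °C
Reagents that add atoms: none
Why: Esterification through the acid chloride with a hindered base avoids nucleophilic amine catalysts that would alkylate on the allylic bromide; no stereocenter.

**Step 8**
Reactants: 11 (1S,2R,6R)-6-(dimethoxymethyl)-2-methyl-3-oxo-2-(prop-2-en-1-yl)cyclohexane-1-carbaldehyde; 15 2-(trimethylsilyl)ethyl 2-(bromomethyl)prop-2-enoate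
Product: 17 2-(trimethylsilyl)ethyl 2-{(2R,3R)-3-[(1S,2R,6R)-6-(dimethoxymethyl)-2-methyl-3-oxo-2-(prop-2-en-1-yl)cyclohexyl]oxiran-2-yl}prop-2-enoate, via sulfonium bromide 16 (not isolated)
Conditions: 15, tetrahydrothiophene, MeCN, rt; then 11, Cs2CO3, −20 °C → rt
Reagents that add atoms: none
Why: Sulfur-ylide (Corey–Chaykovsky-type) epoxidation with a semi-stabilised allylic ylide gives the trans vinyl epoxide, and Felkin–Anh attack anti to the quaternary C10 sets C6 as R (C7 is erased later); the hindered ketone is left alone.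

**Step 9**
Reactants: 17 2-(trimethylsilyl)ethyl 2-{(2R,3R)-3-[(1S,2R,6R)-6-(dimethoxymethyl)-2-methyl-3-oxo-2-(prop-2-en-1-yl)cyclohexyl]oxiran-2-yl}prop-2-enoate
Product: 18 2-(trimethylsilyl)ethyl 2-{(2R,3R)-3-[(1S,2R,6R)-6-(dimethoxymethyl)-2-methyl-3-oxo-2-(2-oxoethyl)cyclohexyl]oxiran-2-yl}prop-2-enoate
Conditions: OsO4 (2 mol%), NaIO4, 2,6-lutidine, dioxane–H2O, rt
Reagents that add atoms: sodium periodate, [Na+].[O-]I(=O)(=O)=O
Why: Lemieux–Johnson cleavage: osmylation prefers the electron-rich terminal allyl alkene over the electron-poor acrylate alkene, so only the C8 aldehyde is released while the buffered medium spares the epoxide.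

**Step 10**
Reactants: 18 2-(trimethylsilyl)ethyl 2-{(2R,3R)-3-[(1S,2R,6R)-6-(dimethoxymethyl)-2-methyl-3-oxo-2-(2-oxoethyl)cyclohexyl]oxiran-2-yl}prop-2-enoate
Product: 20 2-(trimethylsilyl)ethyl (4R,5S,6R,7R,8S,10R)-6,8-dihydroxy-15,15-dimethoxy-1-oxoeudesm-11(13)-en-12-oate, via allylindium alkoxide 19 (not isolated)
Conditions: Pd(PPh3)4 (5 mol%), InI (2 equiv), THF–DMPU, 0.01 M, rt; aq NH4Cl
Reagents that add atoms: none
Why: Proposed new method: zerovalent palladium ionises the vinyl epoxide to a π-allylpalladium alkoxide and InI transmetalates it (redox umpolung) to a 2-(alkoxycarbonyl)allylindium, whose γ-carbon C7 (normally the electrophilic β-carbon of the acrylate) adds to the normally electrophilic C8 aldehyde carbon through a chair transition state closing ring B trans-fused; the preset C6–O bond and the acrylate unit sit equatorial with C6–H eclipsing C7=C11 (least A(1,3) strain, C7 side chain β) and the aldehyde oxygen is equatorial because an axial one would be 1,3-diaxial to the C10 methyl (8α-OH), while attack on the C1 ketone would need C6 axial; closest known reaction types are the intermolecular Pd/InI umpolung allylation of aldehydes with vinyloxiranes and intramolecular Barbier or Nozaki–Hiyama cyclisations of 2-(bromomethyl)acrylates.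

**Step 11**
Reactants: 21 ethyl 2-(hydroxymethyl)prop-2-enoate
Product: 23 2-({[tert-butyl(dimethyl)silyl]oxy}methyl)prop-2-enoic acid, via silyl ether ester 22 (not isolated)
Conditions: TBSCl, imidazole, THF, rt; then LiOH, H2O, 0 °C → rt; dilute HCl to pH 4
Reagents that add atoms: tert-butyldimethylsilyl chloride, CC(C)(C)[Si](C)(C)Cl; lithium hydroxide, [Li+].[OH-]
Why: Silylation of the primary alcohol followed by saponification in the same flask gives the protected acid; the primary silyl ether tolerates LiOH and no stereocenter is involved.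

**Step 12**
Reactants: 20 2-(trimethylsilyl)ethyl (4R,5S,6R,7R,8S,10R)-6,8-dihydroxy-15,15-dimethoxy-1-oxoeudesm-11(13)-en-12-oate; 23 2-({[tert-butyl(dimethyl)silyl]oxy}methyl)prop-2-enoic acid
Product: 24 2-(trimethylsilyl)ethyl (4R,5S,6R,7S,8S,10R)-8-{[2-({[tert-butyl(dimethyl)silyl]oxy}methyl)prop-2-enoyl]oxy}-6-hydroxy-15,15-dimethoxy-1-oxoeudesm-11(13)-en-12-oate
Conditions: DCC, 4-(dimethylamino)pyridine (10 mol%), CH2Cl2, 0 °C
Reagents that add atoms: none
Why: Steglich esterification is site-selective for the 8α-OH (flanked by a CH2) over the 6α-OH, which is shielded by the ring fusion and the peri C4 acetal; no stereocenter changes.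

**Step 13**
Reactants: 24 2-(trimethylsilyl)ethyl (4R,5S,6R,7S,8S,10R)-8-{[2-({[tert-butyl(dimethyl)silyl]oxy}methyl)prop-2-enoyl]oxy}-6-hydroxy-15,15-dimethoxy-1-oxoeudesm-11(13)-en-12-oate
Product: 25 2-(trimethylsilyl)ethyl (1R,4R,5S,6R,7S,8S,10R)-8-{[2-({[tert-butyl(dimethyl)silyl]oxy}methyl)prop-2-enoyl]oxy}-1,6-dihydroxy-15,15-dimethoxyeudesm-11(13)-en-12-oate
Conditions: NaBH4, CeCl3·7H2O, MeOH, −78 °C
Reagents that add atoms: none
Why: Luche reduction is ketone-selective in the presence of the acrylate esters, and axial hydride delivery from the α face (equatorial attack is blocked by the axial C10 methyl) gives the equatorial 1β-alcohol (C1 R).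

**Step 14**
Reactants: 25 2-(trimethylsilyl)ethyl (1R,4R,5S,6R,7S,8S,10R)-8-{[2-({[tert-butyl(dimethyl)silyl]oxy}methyl)prop-2-enoyl]oxy}-1,6-dihydroxy-15,15-dimethoxyeudesm-11(13)-en-12-oate
Product: 26 2-(trimethylsilyl)ethyl (1R,4R,5S,6R,7S,8S,10R)-1,6-dihydroxy-8-{[2-(hydroxymethyl)prop-2-enoyl]oxy}-15-oxoeudesm-11(13)-en-12-oate
Conditions: AcOH–THF–H2O (3:1:1), 35 °C
Reagents that add atoms: water, O
Why: Mild aqueous acid hydrolyses the dimethyl acetal (assisted by the neighbouring 6-OH) and the primary silyl ether while the silylethyl ester keeps C12 from lactonising; the equatorial 4α-formyl group is the thermodynamic epimer.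

**Step 15**
Reactants: 26 2-(trimethylsilyl)ethyl (1R,4R,5S,6R,7S,8S,10R)-1,6-dihydroxy-8-{[2-(hydroxymethyl)prop-2-enoyl]oxy}-15-oxoeudesm-11(13)-en-12-oate
Product: 27 (1R,4R,5S,6R,7S,8S,10R)-1,6-dihydroxy-8-{[2-(hydroxymethyl)prop-2-enoyl]oxy}-15-oxoeudesm-11(13)-en-12-oic acid (CNP0599450.1)
Conditions: tris(dimethylamino)sulfonium difluorotrimethylsilicate (3 equiv), DMF, 0 °C → rt; pH 5.5 phosphate buffer
Reagents that add atoms: none
Why: Fluoride-induced β-elimination of the 2-(trimethylsilyl)ethyl ester frees the C12 acid under non-acidic conditions, so the γ-hydroxy acid is not driven to the 6,12-lactone and the secondary acrylate ester is untouched.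

**Compound list**
1 | 3-methylbut-3-en-2-one | CC(=O)C(C)=C | starting material
2 | tert-butyl(dimethyl)[(3-methylbuta-1,3-dien-2-yl)oxy]silane | C=C(O[Si](C)(C)C(C)(C)C)C(C)=C | intermediate
3 | acrolein (prop-2-enal) | C=CC=O | starting material
4 | (1R)-4-{[tert-butyl(dimethyl)silyl]oxy}-3-methylcyclohex-3-ene-1-carbaldehyde | O=C[C@@H]1CCC(O[Si](C)(C)C(C)(C)C)=C(C)C1 | intermediate
5 | tert-butyl{[(4R)-4-(dimethoxymethyl)-2-methylcyclohex-1-en-1-yl]oxy}dimethylsilane | COC(OC)[C@@H]1CCC(O[Si](C)(C)C(C)(C)C)=C(C)C1 | intermediate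
6 | (4R)-4-(dimethoxymethyl)-2-methylcyclohex-2-en-1-one | CC1=C[C@H](C(OC)OC)CCC1=O | intermediate
7 | (2-methylprop-1-en-1-yl)magnesium bromide | CC(C)=C[Mg]Br | starting material
8 | allyl bromide (3-bromoprop-1-ene) | C=CCBr | starting material
9 | bromomagnesium (3S,4R)-4-(dimethoxymethyl)-2-methyl-3-(2-methylprop-1-en-1-yl)cyclohex-1-en-1-olate | CC1=C(O[Mg]Br)CC[C@@H](C(OC)OC)[C@@H]1C=C(C)C | intermediate
10 | (2R,3S,4R)-4-(dimethoxymethyl)-2-methyl-3-(2-methylprop-1-en-1-yl)-2-(prop-2-en-1-yl)cyclohexan-1-one | C=CC[C@]1(C)[C@@H](C=C(C)C)[C@H](C(OC)OC)CCC1=O | intermediate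
11 | (1S,2R,6R)-6-(dimethoxymethyl)-2-methyl-3-oxo-2-(prop-2-en-1-yl)cyclohexane-1-carbaldehyde | C=CC[C@]1(C)[C@@H](C=O)[C@H](C(OC)OC)CCC1=O | intermediate
12 | 2-(bromomethyl)prop-2-enoic acid | C=C(CBr)C(=O)O | starting material
13 | 2-(trimethylsilyl)ethanol | C[Si](C)(C)CCO | starting material
14 | 2-(bromomethyl)prop-2-enoyl chloride | C=C(CBr)C(=O)Cl | intermediate
15 | 2-(trimethylsilyl)ethyl 2-(bromomethyl)prop-2-enoate | C=C(CBr)C(=O)OCC[Si](C)(C)C | intermediate
16 | 1-(2-{[2-(trimethylsilyl)ethoxy]carbonyl}prop-2-en-1-yl)thiolan-1-ium bromide | C=C(C[S+]1CCCC1)C(=O)OCC[Si](C)(C)C.[Br-] | intermediate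
17 | 2-(trimethylsilyl)ethyl 2-{(2R,3R)-3-[(1S,2R,6R)-6-(dimethoxymethyl)-2-methyl-3-oxo-2-(prop-2-en-1-yl)cyclohexyl]oxiran-2-yl}prop-2-enoate | C=CC[C@]1(C)[C@@H]([C@H]2O[C@@H]2C(=C)C(=O)OCC[Si](C)(C)C)[C@H](C(OC)OC)CCC1=O | intermediate
18 | 2-(trimethylsilyl)ethyl 2-{(2R,3R)-3-[(1S,2R,6R)-6-(dimethoxymethyl)-2-methyl-3-oxo-2-(2-oxoethyl)cyclohexyl]oxiran-2-yl}prop-2-enoate | O=CC[C@]1(C)[C@@H]([C@H]2O[C@@H]2C(=C)C(=O)OCC[Si](C)(C)C)[C@H](C(OC)OC)CCC1=O | intermediate
19 | σ-allyl(iodo)indium alkoxide from ring opening of 18 at C7–O (trivalent indium; six-membered C6–O–In–C13 chelate shown) | O=CC[C@]1(C)[C@@H]([C@H]2O[In](I)CC(C(=O)OCC[Si](C)(C)C)=C2)[C@H](C(OC)OC)CCC1=O | intermediate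
20 | 2-(trimethylsilyl)ethyl (4R,5S,6R,7R,8S,10R)-6,8-dihydroxy-15,15-dimethoxy-1-oxoeudesm-11(13)-en-12-oate | O[C@H]1C[C@]2(C)[C@@H]([C@@H](O)[C@@H]1C(=C)C(=O)OCC[Si](C)(C)C)[C@H](C(OC)OC)CCC2=O | intermediate
21 | ethyl 2-(hydroxymethyl)prop-2-enoate | C=C(CO)C(=O)OCC | starting material
22 | ethyl 2-({[tert-butyl(dimethyl)silyl]oxy}methyl)prop-2-enoate | C=C(CO[Si](C)(C)C(C)(C)C)C(=O)OCC | intermediate
23 | 2-({[tert-butyl(dimethyl)silyl]oxy}methyl)prop-2-enoic acid | C=C(CO[Si](C)(C)C(C)(C)C)C(=O)O | intermediate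
24 | 2-(trimethylsilyl)ethyl (4R,5S,6R,7S,8S,10R)-8-{[2-({[tert-butyl(dimethyl)silyl]oxy}methyl)prop-2-enoyl]oxy}-6-hydroxy-15,15-dimethoxy-1-oxoeudesm-11(13)-en-12-oate | C=C(CO[Si](C)(C)C(C)(C)C)C(=O)O[C@H]1C[C@]2(C)[C@@H]([C@@H](O)[C@@H]1C(=C)C(=O)OCC[Si](C)(C)C)[C@H](C(OC)OC)CCC2=O | intermediate
25 | 2-(trimethylsilyl)ethyl (1R,4R,5S,6R,7S,8S,10R)-8-{[2-({[tert-butyl(dimethyl)silyl]oxy}methyl)prop-2-enoyl]oxy}-1,6-dihydroxy-15,15-dimethoxyeudesm-11(13)-en-12-oate | C=C(CO[Si](C)(C)C(C)(C)C)C(=O)O[C@H]1C[C@]2(C)[C@@H]([C@@H](O)[C@@H]1C(=C)C(=O)OCC[Si](C)(C)C)[C@H](C(OC)OC)CC[C@H]2O | intermediate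
26 | 2-(trimethylsilyl)ethyl (1R,4R,5S,6R,7S,8S,10R)-1,6-dihydroxy-8-{[2-(hydroxymethyl)prop-2-enoyl]oxy}-15-oxoeudesm-11(13)-en-12-oate | C=C(CO)C(=O)O[C@H]1C[C@]2(C)[C@@H]([C@@H](O)[C@@H]1C(=C)C(=O)OCC[Si](C)(C)C)[C@H](C=O)CC[C@H]2O | intermediate
27 | (1R,4R,5S,6R,7S,8S,10R)-1,6-dihydroxy-8-{[2-(hydroxymethyl)prop-2-enoyl]oxy}-15-oxoeudesm-11(13)-en-12-oic acid (CNP0599450.1) | C=C(CO)C(=O)O[C@H]1C[C@]2(C)[C@@H]([C@@H](O)[C@@H]1C(=C)C(=O)O)[C@H](C=O)CC[C@H]2O | target

**Step count**
- Total: 15 steps.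
- Longest linear sequence: 13 steps (steps 1–6, 8–10, 12–15); steps 7 and 11 make the two side fragments.

**Three steps most likely to fail**

Step 10 (ring-closing umpolung allylation). The risks are a closed transition state through the chelated (Z)-allylindium that would give the axial 8β-alcohol, and capture of the π-allylpalladium alkoxide by the aldehyde as a dioxolane. The fallback sets out from 18 and comes back at 20. Pd(PPh3)4-catalysed 1,4-opening of the vinyl epoxide with AcOH gives 2-(trimethylsilyl)ethyl (2E,4S)-2-(acetoxymethyl)-4-[(1S,2R,6R)-6-(dimethoxymethyl)-2-methyl-3-oxo-2-(2-oxoethyl)cyclohexyl]-4-hydroxybut-2-enoate F1. SmI2 in THF–MeOH at −78 °C then reduces the aldehyde (through its open form) to a ketyl, which adds 6-exo to C7 of the enoate. The bulky O–Sm group stays equatorial, away from the C10 methyl, and the samarium enolate expels acetate to restore the methylene ester, giving 20 without any closed allylmetal transition state.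

Step 8 (ylide epoxidation of the hindered aldehyde). The risks are sluggish addition, C5 epimerisation by base, and insufficient Felkin–Anh control at C6. The fallback sets out from 11 and comes back at 17. Compound 15 and PPh3 give triphenyl(2-{[2-(trimethylsilyl)ethoxy]carbonyl}prop-2-en-1-yl)phosphonium bromide F2. Its ylide (K2CO3) olefinates 11 to 2-(trimethylsilyl)ethyl (3E)-4-[(1S,2R,6R)-6-(dimethoxymethyl)-2-methyl-3-oxo-2-(prop-2-en-1-yl)cyclohexyl]-2-methylidenebut-3-enoate F3. Shi epoxidation (D-fructose-derived ketone, Oxone, buffered MeCN–dimethoxymethane, 0 °C) then oxidises the electron-rich disubstituted C6=C7 alkene under reagent control to the (6R,7R)-epoxide 17.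

Step 12 (acylation of 8-OH in the presence of 6-OH). The risk is competing acylation at O6. The fallback sets out from 20 and comes back at 26. Pyridinium p-toluenesulfonate (cat.) in CH2Cl2 over 4 Å sieves lets the 6-OH displace one methoxy group of the peri acetal, giving 2-(trimethylsilyl)ethyl (4R,5S,6R,7R,8S,10R)-6,15-epoxy-8-hydroxy-15-methoxy-1-oxoeudesm-11(13)-en-12-oate F4, which leaves 8-OH as the only free hydroxyl. Acylation with 23 (DCC, 4-(dimethylamino)pyridine) gives the 8-O-{2-[(tert-butyldimethylsilyloxy)methyl]prop-2-enoyl} ester of the cyclic acetal F5. Luche reduction gives its 1β-alcohol F6, and the AcOH–THF–H2O treatment of step 14 opens the cyclic acetal and removes the silyl ether to give 26.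

**Further compounds**
F1 | step 10 | 2-(trimethylsilyl)ethyl (2E,4S)-2-(acetoxymethyl)-4-[(1S,2R,6R)-6-(dimethoxymethyl)-2-methyl-3-oxo-2-(2-oxoethyl)cyclohexyl]-4-hydroxybut-2-enoate | O=CC[C@]1(C)[C@@H]([C@@H](O)/C=C(\COC(C)=O)C(=O)OCC[Si](C)(C)C)[C@H](C(OC)OC)CCC1=O
F2 | step 8 | triphenyl(2-{[2-(trimethylsilyl)ethoxy]carbonyl}prop-2-en-1-yl)phosphonium bromide | C=C(C[P+](c1ccccc1)(c1ccccc1)c1ccccc1)C(=O)OCC[Si](C)(C)C.[Br-]
F3 | step 8 | 2-(trimethylsilyl)ethyl (3E)-4-[(1S,2R,6R)-6-(dimethoxymethyl)-2-methyl-3-oxo-2-(prop-2-en-1-yl)cyclohexyl]-2-methylidenebut-3-enoate | C=CC[C@]1(C)[C@@H](/C=C/C(=C)C(=O)OCC[Si](C)(C)C)[C@H](C(OC)OC)CCC1=O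
F4 | step 12 | 2-(trimethylsilyl)ethyl (4R,5S,6R,7R,8S,10R)-6,15-epoxy-8-hydroxy-15-methoxy-1-oxoeudesm-11(13)-en-12-oate (one C15 anomer shown) | O[C@H]1C[C@]2(C)[C@H]3[C@@H](O[C@@H](OC)[C@@H]3CCC2=O)[C@@H]1C(=C)C(=O)OCC[Si](C)(C)C
F5 | step 12 | 2-(trimethylsilyl)ethyl (4R,5S,6R,7R,8S,10R)-8-{[2-({[tert-butyl(dimethyl)silyl]oxy}methyl)prop-2-enoyl]oxy}-6,15-epoxy-15-methoxy-1-oxoeudesm-11(13)-en-12-oate | C=C(CO[Si](C)(C)C(C)(C)C)C(=O)O[C@H]1C[C@]2(C)[C@H]3[C@@H](O[C@@H](OC)[C@@H]3CCC2=O)[C@@H]1C(=C)C(=O)OCC[Si](C)(C)C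
F6 | step 12 | 2-(trimethylsilyl)ethyl (1R,4R,5S,6R,7R,8S,10R)-8-{[2-({[tert-butyl(dimethyl)silyl]oxy}methyl)prop-2-enoyl]oxy}-6,15-epoxy-1-hydroxy-15-methoxyeudesm-11(13)-en-12-oate | C=C(CO[Si](C)(C)C(C)(C)C)C(=O)O[C@H]1C[C@]2(C)[C@H]3[C@@H](O[C@@H](OC)[C@@H]3CC[C@H]2O)[C@@H]1C(=C)C(=O)OCC[Si](C)(C)C
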